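**Plan**

1. The target is a dihydrofuran (O1, C2, C3, C3a, C7a) fused to an enolised cyclohexadienone, that is, a dearomatised acylphloroglucinol. The retrosynthesis cuts C3–C3a and O1–C2 together, then the two ring–prenyl bonds, then the ring–acyl bond.
2. Enabling feature: C3a and O1 are the 1,3-related carbon/oxygen nucleophile pair of deoxyhumulone (a prenyl-bearing ring carbon and the neighbouring para oxygen). C3 and C2 are the 1,2-related electrophile pair of an epoxy-prenyl iodide (CH2–I and epoxide CH). The side-chain tertiary OH is the released epoxide oxygen.
3. Forward: phloroglucinol is acylated and then C-prenylated twice, which places every ring carbon. The last step dearomatises the ring and closes the dihydrofuran in one operation.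
4. Stereochemistry: C2 comes from a Katsuki–Sharpless epoxidation of prenol and is transferred with inversion in the 5-exo epoxide opening. C3a is chosen by a chiral ammonium counter-ion that differentiates the two enantiotopic faces of each prenyl-bearing carbon of the mirror-symmetric phenoxide.
5. The route is convergent: 5 steps, longest linear sequence 3.

Key step: step 5

Remark: 5, 9 and 10 are enolised beta-triketones and are drawn as one tautomer each; the sense of face selection by the cinchonidinium ion pair cannot be predicted with certainty, so the cinchonidine-derived salt is written and the pseudoenantiomeric cinchonine-derived salt would take its place if that one proves to be the partner matched with 8.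

**Route**

Step 1
Reactants: 1 phloroglucinol (benzene-1,3,5-triol); 2 isovaleryl chloride (3-methylbutanoyl chloride)
Product: 3 phlorisovalerophenone [3-methyl-1-(2,4,6-trihydroxyphenyl)butan-1-one]
Conditions: AlCl3 (3 equiv), PhNO2, 23 to 65 °C; ice/aq HCl
Reagents that add atoms: none
Why: Friedel–Crafts C-acylation of the highly activated arene; the chelated aryl ketone that forms is deactivated, so a second acylation should not follow.

Step 2
Reactants: 3 phlorisovalerophenone; 4 prenyl bromide (1-bromo-3-methylbut-2-ene)
Product: 5 deoxyhumulone [3-methyl-1-[2,4,6-trihydroxy-3,5-bis(3-methylbut-2-en-1-yl)phenyl]butan-1-one]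
Conditions: 4 (2.1 equiv), 10% aq KOH, 0 °C, Ar
Reagents that add atoms: none
Why: Double C-alkylation of the ambident phloroglucinol phenoxide at its two free ring positions, favoured in water where hydrogen bonding blocks the oxygens; two equivalents of 4 at 0 °C should hold back the third, dearomatising prenylation.

Step 3
Reactants: 6 prenol (3-methylbut-2-en-1-ol)
Product: 7 [(2R)-3,3-dimethyloxiran-2-yl]methanol
Conditions: Ti(OiPr)4 (5 mol %), D-(−)-diisopropyl tartrate (6 mol %), tBuOOH (1.5 equiv, anhydrous), 4 Å MS, CH2Cl2, −20 °C; work-up without water, distillation
Reagents that add atoms: tert-butyl hydroperoxide, CC(C)(C)OO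
Why: Katsuki–Sharpless asymmetric epoxidation of an allylic alcohol; the D-(−)-tartrate titanium complex should deliver oxygen to the alkene face that gives the (2R)-epoxy alcohol, the stereocentre that later becomes C2 of 10.

Step 4
Reactants: 7 [(2R)-3,3-dimethyloxiran-2-yl]methanol
Product: 8 (3S)-3-(iodomethyl)-2,2-dimethyloxirane
Conditions: PPh3, imidazole, I2, Et2O/MeCN 3:1, 0 °C, dark
Reagents that add atoms: iodine, II
Why: Appel-type substitution of the primary alcohol through its alkoxyphosphonium ion in a buffered medium that spares the epoxide; the stereocentre is untouched and its descriptor changes from R to S only by priority.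

Step 5
Reactants: 5 deoxyhumulone; 8 (3S)-3-(iodomethyl)-2,2-dimethyloxirane
Product: 10 (2S,3aS)-6-hydroxy-2-(2-hydroxypropan-2-yl)-5-(3-methylbutanoyl)-3a,7-bis(3-methylbut-2-en-1-yl)-3,3a-dihydro-1-benzofuran-4(2H)-one, via epoxy dienone 9 (not isolated)
Conditions: 8 (1.3 equiv), O-allyl-N-(9-anthracenylmethyl)cinchonidinium bromide (20 mol %), CsOH·H2O (4 equiv), 4 Å MS, toluene/CH2Cl2 3:1, Ar, −40 to 0 °C, then 23 °C; aq NaH2PO4
Reagents that add atoms: none
Why: Proposed new method: the caesium phenoxide of 5, paired with the chiral ammonium ion, attacks the primary iodide of 8 through a prenyl-bearing ring carbon (SN2, dearomatisation to the 6,6-disubstituted dienone 9), and the enol oxygen between the two prenylated carbons then opens the epoxide at its secondary carbon; the closest known reaction types are the dearomatising C-alkylation of 3,5-diprenylated acylphloroglucinols by alkyl halides, the cinchona-ammonium-controlled enantioselective alkylative dearomatisation of such phenoxides with allylic Michael-type electrophiles, and the base-induced cyclisation of ortho-(2,3-epoxy-3-methylbutyl)phenols, whose union with an sp3 iodide in one asymmetric operation has not been shown. The dihydrofuran closes 5-exo-tet by backside attack, and the basic medium keeps the 6-endo attack at the tertiary epoxide carbon, which needs acid, out of reach. C2 is therefore set by the reagent: inversion at the (R)-epoxide carbon of 9 gives (2S) and releases the tertiary alkoxide of the side chain. C3a is set by the catalyst: the phenoxide of 5 is mirror-symmetric, the two faces of each prenyl-bearing carbon are enantiotopic, and the tight chiral ion pair should expose only one of them, the remote stereocentre of 8 being unable to decide this alone. The step needs C- over O-alkylation, for which the soft iodide and the shielding of the only unchelated oxygen by its two flanking prenyl groups are relied on, and it needs closure through that para-derived oxygen, which is free while the oxygens next to the acyl group are held in the hydrogen-bonded beta-triketone array. Either prenyl-bearing carbon gives the same constitution, and the acyl-bearing carbon is the least nucleophilic ring position, so no further site selectivity is required.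

**Compound list**

1 | phloroglucinol (benzene-1,3,5-triol) | Oc1cc(O)cc(O)c1 | starting material
2 | isovaleryl chloride (3-methylbutanoyl chloride) | CC(C)CC(=O)Cl | starting material
3 | phlorisovalerophenone, 3-methyl-1-(2,4,6-trihydroxyphenyl)butan-1-one | CC(C)CC(=O)c1c(O)cc(O)cc1O | intermediate
4 | prenyl bromide (1-bromo-3-methylbut-2-ene) | CC(C)=CCBr | starting material
5 | deoxyhumulone, 3-methyl-1-[2,4,6-trihydroxy-3,5-bis(3-methylbut-2-en-1-yl)phenyl]butan-1-one | CC(C)CC(=O)c1c(O)c(CC=C(C)C)c(O)c(CC=C(C)C)c1O | intermediate
6 | prenol (3-methylbut-2-en-1-ol) | CC(C)=CCO | starting material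
7 | [(2R)-3,3-dimethyloxiran-2-yl]methanol | OC[C@H]1OC1(C)C | intermediate
8 | (3S)-3-(iodomethyl)-2,2-dimethyloxirane | IC[C@H]1OC1(C)C | intermediate
9 | (6S)-6-{[(2R)-3,3-dimethyloxiran-2-yl]methyl}-3,5-dihydroxy-2-(3-methylbutanoyl)-4,6-bis(3-methylbut-2-en-1-yl)cyclohexa-2,4-dien-1-one | CC(C)=CCC1=C(O)[C@@](C[C@H]2OC2(C)C)(CC=C(C)C)C(=O)C(C(=O)CC(C)C)=C1O | intermediate
10 | (2S,3aS)-6-hydroxy-2-(2-hydroxypropan-2-yl)-5-(3-methylbutanoyl)-3a,7-bis(3-methylbut-2-en-1-yl)-3,3a-dihydro-1-benzofuran-4(2H)-one | CC(C)=CCC1=C2O[C@H](C(C)(C)O)C[C@]2(CC=C(C)C)C(=O)C(C(=O)CC(C)C)=C1O | target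

**Step count and risks**

Total step count: 5. Longest linear sequence: 3 steps (1 to 3 to 5 to 10, or 6 to 7 to 8 to 10).

Steps most likely to fail:

1. Step 5. The phenoxide may react through its para oxygen instead of carbon under ion-pair conditions. The ion pair may discriminate poorly between the enantiotopic faces of the reacting ring carbon, which would give both epimers at C3a. The ring may also close through an acyl-side oxygen. Fallback, with known reaction types only: setting out from 5, dearomatising C-prenylation with 4 (NaOMe, MeOH, 0 °C) should give lupulone F1. A Shi epoxidation of F1 (D-fructose-derived ketone, one equivalent of KHSO5, K2CO3 buffer, MeCN/dimethoxymethane/water, 0 °C) should oxidise a geminal prenyl group from the face that gives the (R)-epoxide. This affords 9 together with its epimer at the quaternary carbon, the (6R)-epoxy dienone F2. Both should close 5-exo (K2CO3, MeOH) to 10 and to the (2S,3aR) epimer of 10 F3, which is removed by chromatography. The fallback comes back to the route at 9.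

2. Step 2. Over-alkylation with dearomatisation, O-prenylation and incomplete double alkylation all drain material. Fallback: setting out from 3, a Friedel–Crafts prenylation with 2-methylbut-3-en-2-ol and BF3·OEt2 in dioxane at 23 °C alkylates only the free ring C–H positions through the dimethylallyl cation and cannot dearomatise the ring. It comes back to the route at 5 and makes no new compound (F0).

3. Step 3. The small, volatile, water-miscible epoxy alcohol may be lost on isolation or opened by the titanium alkoxide, and the enantiomeric purity of an oil cannot be raised. Fallback: setting out from 6, the same epoxidation is run but the product is captured in the reaction mixture (TsCl, Et3N, DMAP, −20 to 0 °C) as the crystalline [(2R)-3,3-dimethyloxiran-2-yl]methyl 4-methylbenzenesulfonate F4. This is recrystallised and then converted by Finkelstein exchange (NaI, acetone, 23 °C) to the iodide. The fallback comes back to the route at 8 and bypasses isolated 7 and step 4.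

Further compounds
F1 | step 5 | lupulone, 3,5-dihydroxy-2-(3-methylbutanoyl)-4,6,6-tris(3-methylbut-2-en-1-yl)cyclohexa-2,4-dien-1-one | CC(C)=CCC1=C(O)C(CC=C(C)C)(CC=C(C)C)C(=O)C(C(=O)CC(C)C)=C1O
F2 | step 5 | (6R)-6-{[(2R)-3,3-dimethyloxiran-2-yl]methyl}-3,5-dihydroxy-2-(3-methylbutanoyl)-4,6-bis(3-methylbut-2-en-1-yl)cyclohexa-2,4-dien-1-one | CC(C)=CCC1=C(O)[C@](C[C@H]2OC2(C)C)(CC=C(C)C)C(=O)C(C(=O)CC(C)C)=C1O
F3 | step 5 | (2S,3aR)-6-hydroxy-2-(2-hydroxypropan-2-yl)-5-(3-methylbutanoyl)-3a,7-bis(3-methylbut-2-en-1-yl)-3,3a-dihydro-1-benzofuran-4(2H)-one | CC(C)=CCC1=C2O[C@H](C(C)(C)O)C[C@@]2(CC=C(C)C)C(=O)C(C(=O)CC(C)C)=C1O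
F0 | step 2 | none | none
F4 | step 3 | [(2R)-3,3-dimethyloxiran-2-yl]methyl 4-methylbenzenesulfonate | Cc1ccc(cc1)S(=O)(=O)OC[C@H]1OC1(C)C
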